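**Plan**

- Retrosynthetic cuts: C–Br back to C–OH (inversion); the enyne C(sp2)–C(sp) bond and its C=C back to an aldehyde on the C2 arm; the hexenyl C=C and the C1'–C2' bond back to an aldehyde on C5; C3–OAc back to C3–acetyl; then both C–C bonds of the oxolane, C2–C3 and C4–C5, back to an acyclic acetal of a vinyl diol.
- Enabling feature: in the oxolane (O1, C2–C5) the C3 acetate is the Baeyer–Villiger image of a C3 acetyl group, C4 is a bare CH2, and the substituents on C2, C3 and C5 are all cis. This is the pattern that a Prins cyclization–pinacol rearrangement of a 4-vinyl-1,3-dioxolane delivers.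
- Forward order: (R)-α-hydroxy-γ-butyrolactone → methyl ketone → silyl ether → vinyl diol → acetal with (benzyloxy)acetaldehyde → the only ring (oxolane) in step 5 → acetate → C5 arm (allylation, cross-metathesis) → C2 arm (Takai, Sonogashira) → bromide → desilylation.
- Stereochemistry: C2 comes from the lactone (chiral pool). C3 and C5 come from the chair transition state and the suprafacial 1,2-shift of the key step, which is stereoconvergent for all four acetal diastereomers. The carbinol comes from Felkin–Anh allylation and is inverted to the (R)-bromide by SN2. Both alkenes are E, from cross-metathesis and Takai olefination.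

Key step: step 5

Assumption: compound 2 is written as the open-chain ketone, which equilibrates with its cyclic hemiketal; both react through the open form.

**Route**

Step 1
Reactants: 1 (3R)-3-hydroxyoxolan-2-one
Product: 2 (3R)-3,5-dihydroxypentan-2-one
Conditions: MeLi (2.1 equiv), THF, −78 °C; AcOH quench at −78 °C
Reagents that add atoms: methyllithium, [Li]C
Why: Mono-addition of an organolithium to a lactone: the first equivalent forms the lithium alkoxide, the second adds to the lactone carbonyl, and the lithium hemiketal alkoxide does not collapse before the quench, so the ketone level is reached without over-addition and the carbinol centre is untouched.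

Step 2
Reactants: 2 (3R)-3,5-dihydroxypentan-2-one
Product: 3 (3R)-5-[(tert-butyldiphenylsilyl)oxy]-3-hydroxypentan-2-one
Conditions: t-BuPh2SiCl, imidazole, CH2Cl2, 0 °C
Reagents that add atoms: tert-butyl(chloro)diphenylsilane, CC(C)(C)[Si](Cl)(c1ccccc1)c1ccccc1
Why: Selective silylation: the hindered silyl chloride should react only at the primary hydroxyl of the open-chain form, which also locks the compound as the acyclic ketone.

Step 3
Reactants: 3 (3R)-5-[(tert-butyldiphenylsilyl)oxy]-3-hydroxypentan-2-one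
Product: 4 (3R)-1-[(tert-butyldiphenylsilyl)oxy]-4-methylhex-5-ene-3,4-diol (both C4 epimers)
Conditions: CH2=CHMgBr (2.5 equiv), THF, −78 to 0 °C; aq. NH4Cl
Reagents that add atoms: vinylmagnesium bromide, C=C[Mg]Br
Why: Grignard addition to the magnesium alkoxide of an α-hydroxy ketone; the new tertiary carbinol may form as a mixture, which is harmless because this carbon becomes the acetyl carbonyl carbon in step 5.

Step 4
Reactants: 4 (3R)-1-[(tert-butyldiphenylsilyl)oxy]-4-methylhex-5-ene-3,4-diol; 5 (benzyloxy)acetaldehyde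
Product: 6 (4R)-2-[(benzyloxy)methyl]-4-{2-[(tert-butyldiphenylsilyl)oxy]ethyl}-5-ethenyl-5-methyl-1,3-dioxolane (mixture at C2 and C5)
Conditions: pyridinium p-toluenesulfonate (cat.), MgSO4, CH2Cl2, rt
Reagents that add atoms: none
Why: Acid-catalysed acetalisation of a 1,2-diol with an aldehyde gives the 1,3-dioxolane; the mixture at the acetal carbon and the tertiary carbon is used as such.

Step 5
Reactants: 6 (4R)-2-[(benzyloxy)methyl]-4-{2-[(tert-butyldiphenylsilyl)oxy]ethyl}-5-ethenyl-5-methyl-1,3-dioxolane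
Product: 7 1-[(2R,3R,5R)-5-[(benzyloxy)methyl]-2-{2-[(tert-butyldiphenylsilyl)oxy]ethyl}oxolan-3-yl]ethan-1-one (all-cis)
Conditions: SnCl4 (2 equiv), CH2Cl2, −78 to −20 °C
Reagents that add atoms: none
Why: SnCl4 opens the dioxolane at the tertiary allylic oxygen to the (E)-oxocarbenium ion on the secondary oxygen, the vinyl group attacks it (Prins cyclization, 6-endo-trig, forming C4–C5) through a chair with the silyloxyethyl and benzyloxymethyl groups both equatorial, and the resulting oxan-4-yl cation is quenched by 1,2-shift of ring carbon C2 from the tin-alkoxide carbon to the cationic carbon (pinacol rearrangement, ring contraction from six to five atoms), which forms the C2–C3 bond, closes the oxolane and turns the tertiary carbinol carbon into the acetyl carbonyl. The closest known reaction type is the Prins cyclization–pinacol rearrangement of 4-alkenyl-1,3-dioxolanes to 3-acyltetrahydrofurans. The 2,5-cis relation (C5) follows from the diequatorial chair, and C3 is set because C2 migrates suprafacially onto the cation face it already faces, which leaves the acetyl group cis to both ring substituents; C2 migrates with retention, so the single stereocentre taken from lactone 1 controls C3 and C5. The step is stereoconvergent: the four diastereomers of 6 differ only at the acetal carbon, which becomes planar in the oxocarbenium ion, and at the tertiary carbon, which becomes the carbonyl carbon. It needs selectivity between the two acetal oxygens, secured because only the oxocarbenium ion on the secondary oxygen holds the alkene in reach of a six-membered transition state while the other ionisation is reversible, and it needs the kinetic all-cis product to persist, secured by low temperature and immediate oxidation in step 6.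

Step 6
Reactants: 7 1-[(2R,3R,5R)-5-[(benzyloxy)methyl]-2-{2-[(tert-butyldiphenylsilyl)oxy]ethyl}oxolan-3-yl]ethan-1-one
Product: 8 (2R,3R,5R)-5-[(benzyloxy)methyl]-2-{2-[(tert-butyldiphenylsilyl)oxy]ethyl}oxolan-3-yl acetate
Conditions: (CF3CO)2O, urea·H2O2, Na2HPO4, CH2Cl2, 0 °C
Reagents that add atoms: trifluoroperacetic acid, OOC(=O)C(F)(F)F (made in the flask from trifluoroacetic anhydride, O=C(OC(=O)C(F)(F)F)C(F)(F)F, and urea hydrogen peroxide, NC(N)=O.OO)
Why: Baeyer–Villiger oxidation of the methyl ketone: the secondary ring carbon C3 should migrate in preference to methyl and with retention, so the acetyl group becomes the C3 acetate of the target directly, and the fast, buffered peracid limits epimerisation next to the ketone.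

Step 7
Reactants: 8 (2R,3R,5R)-5-[(benzyloxy)methyl]-2-{2-[(tert-butyldiphenylsilyl)oxy]ethyl}oxolan-3-yl acetate
Product: 9 (2R,3R,5R)-2-{2-[(tert-butyldiphenylsilyl)oxy]ethyl}-5-(hydroxymethyl)oxolan-3-yl acetate
Conditions: H2 (1 atm), Pd/C, EtOAc, rt
Reagents that add atoms: none
Why: Hydrogenolysis of the benzyl ether under neutral conditions leaves the acetate and the silyl ether in place.

Step 8
Reactants: 9 (2R,3R,5R)-2-{2-[(tert-butyldiphenylsilyl)oxy]ethyl}-5-(hydroxymethyl)oxolan-3-yl acetate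
Product: 10 (2R,3R,5R)-2-{2-[(tert-butyldiphenylsilyl)oxy]ethyl}-5-formyloxolan-3-yl acetate
Conditions: Dess–Martin periodinane, CH2Cl2, 0 °C to rt
Reagents that add atoms: none
Why: Dess–Martin oxidation is non-basic, so the α-alkoxy aldehyde should keep its configuration at C5; it is used directly.

Step 9
Reactants: 10 (2R,3R,5R)-2-{2-[(tert-butyldiphenylsilyl)oxy]ethyl}-5-formyloxolan-3-yl acetate
Product: 11 (2R,3R,5R)-2-{2-[(tert-butyldiphenylsilyl)oxy]ethyl}-5-[(1S)-1-hydroxybut-3-en-1-yl]oxolan-3-yl acetate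
Conditions: CH2=CHCH2SiMe3, BF3·OEt2, CH2Cl2, −78 °C
Reagents that add atoms: allyltrimethylsilane, C=CC[Si](C)(C)C
Why: Hosomi–Sakurai allylation under a monodentate Lewis acid follows the polar Felkin–Anh model, so the allyl group should add anti to the C5–O1 bond and give the (S)-carbinol (anti to the ring oxygen).

Step 10
Reactants: 11 (2R,3R,5R)-2-{2-[(tert-butyldiphenylsilyl)oxy]ethyl}-5-[(1S)-1-hydroxybut-3-en-1-yl]oxolan-3-yl acetate
Product: 12 (2R,3R,5R)-2-{2-[(tert-butyldiphenylsilyl)oxy]ethyl}-5-[(1S,3E)-1-hydroxyhex-3-en-1-yl]oxolan-3-yl acetate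
Conditions: (E)-hex-3-ene (excess), RuCl2(=CHPh)(PCy3)(H2IMes) (second-generation Grubbs catalyst, cat.), CH2Cl2, 40 °C
Reagents that add atoms: (E)-hex-3-ene, CC/C=C/CC
Why: Cross-metathesis of the terminal alkene with an excess of the symmetrical internal alkene; secondary metathesis should bring the new disubstituted alkene to the favoured E geometry while but-1-ene leaves.

Step 11
Reactants: 12 (2R,3R,5R)-2-{2-[(tert-butyldiphenylsilyl)oxy]ethyl}-5-[(1S,3E)-1-hydroxyhex-3-en-1-yl]oxolan-3-yl acetate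
Product: 13 (2R,3R,5R)-2-(2-hydroxyethyl)-5-[(1S,3E)-1-hydroxyhex-3-en-1-yl]oxolan-3-yl acetate
Conditions: HF·pyridine, pyridine, THF, 0 °C to rt
Reagents that add atoms: none
Why: Fluoride-driven cleavage of the silyl ether under weakly acidic conditions should leave the acetate in place and unmigrated.

Step 12
Reactants: 13 (2R,3R,5R)-2-(2-hydroxyethyl)-5-[(1S,3E)-1-hydroxyhex-3-en-1-yl]oxolan-3-yl acetate
Product: 14 (2R,3R,5R)-5-[(1S,3E)-1-hydroxyhex-3-en-1-yl]-2-(2-oxoethyl)oxolan-3-yl acetate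
Conditions: TEMPO (cat.), PhI(OAc)2, CH2Cl2, rt
Reagents that add atoms: none
Why: Oxoammonium (TEMPO) oxidation is selective for the primary alcohol over the hindered secondary one and stops at the aldehyde.

Step 13
Reactants: 14 (2R,3R,5R)-5-[(1S,3E)-1-hydroxyhex-3-en-1-yl]-2-(2-oxoethyl)oxolan-3-yl acetate
Product: 15 (2R,3R,5R)-5-[(1S,3E)-1-hydroxyhex-3-en-1-yl]-2-[(2E)-3-iodoprop-2-en-1-yl]oxolan-3-yl acetate
Conditions: CrCl2 (excess), CHI3, THF, 0 °C to rt
Reagents that add atoms: iodoform, IC(I)I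
Why: Takai olefination: the geminal dichromium species from iodoform adds to the aldehyde and eliminates to the (E)-vinyl iodide under non-basic conditions, so the β-alkoxy aldehyde should not eliminate and the free hydroxyl and the acetate are tolerated.

Step 14
Reactants: 15 (2R,3R,5R)-5-[(1S,3E)-1-hydroxyhex-3-en-1-yl]-2-[(2E)-3-iodoprop-2-en-1-yl]oxolan-3-yl acetate
Product: 16 (2R,3R,5R)-5-[(1S,3E)-1-hydroxyhex-3-en-1-yl]-2-[(2E)-5-(trimethylsilyl)pent-2-en-4-yn-1-yl]oxolan-3-yl acetate
Conditions: Me3SiC≡CH, Pd(PPh3)4 (cat.), CuI (cat.), i-Pr2NH, THF, rt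
Reagents that add atoms: ethynyltrimethylsilane, C#C[Si](C)(C)C
Why: Sonogashira coupling of the vinyl iodide proceeds with retention of the E geometry and tolerates the hydroxyl and the acetate.

Step 15
Reactants: 16 (2R,3R,5R)-5-[(1S,3E)-1-hydroxyhex-3-en-1-yl]-2-[(2E)-5-(trimethylsilyl)pent-2-en-4-yn-1-yl]oxolan-3-yl acetate
Product: 17 (2R,3R,5R)-5-[(1R,3E)-1-bromohex-3-en-1-yl]-2-[(2E)-5-(trimethylsilyl)pent-2-en-4-yn-1-yl]oxolan-3-yl acetate
Conditions: CBr4, P(n-C8H17)3, toluene, 70 °C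
Reagents that add atoms: tetrabromomethane, BrC(Br)(Br)Br
Why: Appel-type bromination: the alkoxyphosphonium ion is displaced by bromide with inversion (SN2), which should turn the (S)-carbinol into the (R)-bromide.

Step 16
Reactants: 17 (2R,3R,5R)-5-[(1R,3E)-1-bromohex-3-en-1-yl]-2-[(2E)-5-(trimethylsilyl)pent-2-en-4-yn-1-yl]oxolan-3-yl acetate
Product: 18 trans-kumausyne
Conditions: Bu4NF, AcOH, THF, 0 °C
Reagents that add atoms: none
Why: Fluoride cleaves the C(sp)–Si bond, and buffering with acetic acid should keep the medium too weakly basic for acetate cleavage or E2 loss of HBr.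

**Compound list**

1 | (3R)-3-hydroxyoxolan-2-one ((R)-α-hydroxy-γ-butyrolactone) | O[C@@H]1CCOC1=O | starting material
2 | (3R)-3,5-dihydroxypentan-2-one (in equilibrium with its cyclic hemiketal) | CC(=O)[C@H](O)CCO | intermediate
3 | (3R)-5-[(tert-butyldiphenylsilyl)oxy]-3-hydroxypentan-2-one | CC(=O)[C@H](O)CCO[Si](c1ccccc1)(c1ccccc1)C(C)(C)C | intermediate
4 | (3R)-1-[(tert-butyldiphenylsilyl)oxy]-4-methylhex-5-ene-3,4-diol (both C4 epimers) | CC(C)(C)[Si](c1ccccc1)(c1ccccc1)OCC[C@@H](O)C(C)(O)C=C | intermediate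
5 | (benzyloxy)acetaldehyde | O=CCOCc1ccccc1 | starting material
6 | (4R)-2-[(benzyloxy)methyl]-4-{2-[(tert-butyldiphenylsilyl)oxy]ethyl}-5-ethenyl-5-methyl-1,3-dioxolane (mixture at C2 and C5) | CC(C)(C)[Si](c1ccccc1)(c1ccccc1)OCC[C@H]1OC(COCc2ccccc2)OC1(C)C=C | intermediate
7 | 1-[(2R,3R,5R)-5-[(benzyloxy)methyl]-2-{2-[(tert-butyldiphenylsilyl)oxy]ethyl}oxolan-3-yl]ethan-1-one | CC(C)(C)[Si](c1ccccc1)(c1ccccc1)OCC[C@H]1O[C@@H](COCc2ccccc2)C[C@H]1C(C)=O | intermediate
8 | (2R,3R,5R)-5-[(benzyloxy)methyl]-2-{2-[(tert-butyldiphenylsilyl)oxy]ethyl}oxolan-3-yl acetate | CC(C)(C)[Si](c1ccccc1)(c1ccccc1)OCC[C@H]1O[C@@H](COCc2ccccc2)C[C@H]1OC(C)=O | intermediate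
9 | (2R,3R,5R)-2-{2-[(tert-butyldiphenylsilyl)oxy]ethyl}-5-(hydroxymethyl)oxolan-3-yl acetate | CC(C)(C)[Si](c1ccccc1)(c1ccccc1)OCC[C@H]1O[C@@H](CO)C[C@H]1OC(C)=O | intermediate
10 | (2R,3R,5R)-2-{2-[(tert-butyldiphenylsilyl)oxy]ethyl}-5-formyloxolan-3-yl acetate | CC(C)(C)[Si](c1ccccc1)(c1ccccc1)OCC[C@H]1O[C@@H](C=O)C[C@H]1OC(C)=O | intermediate
11 | (2R,3R,5R)-2-{2-[(tert-butyldiphenylsilyl)oxy]ethyl}-5-[(1S)-1-hydroxybut-3-en-1-yl]oxolan-3-yl acetate | CC(C)(C)[Si](c1ccccc1)(c1ccccc1)OCC[C@H]1O[C@@H]([C@@H](O)CC=C)C[C@H]1OC(C)=O | intermediate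
12 | (2R,3R,5R)-2-{2-[(tert-butyldiphenylsilyl)oxy]ethyl}-5-[(1S,3E)-1-hydroxyhex-3-en-1-yl]oxolan-3-yl acetate | CC(C)(C)[Si](c1ccccc1)(c1ccccc1)OCC[C@H]1O[C@@H]([C@@H](O)C/C=C/CC)C[C@H]1OC(C)=O | intermediate
13 | (2R,3R,5R)-2-(2-hydroxyethyl)-5-[(1S,3E)-1-hydroxyhex-3-en-1-yl]oxolan-3-yl acetate | OCC[C@H]1O[C@@H]([C@@H](O)C/C=C/CC)C[C@H]1OC(C)=O | intermediate
14 | (2R,3R,5R)-5-[(1S,3E)-1-hydroxyhex-3-en-1-yl]-2-(2-oxoethyl)oxolan-3-yl acetate | O=CC[C@H]1O[C@@H]([C@@H](O)C/C=C/CC)C[C@H]1OC(C)=O | intermediate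
15 | (2R,3R,5R)-5-[(1S,3E)-1-hydroxyhex-3-en-1-yl]-2-[(2E)-3-iodoprop-2-en-1-yl]oxolan-3-yl acetate | I/C=C/C[C@H]1O[C@@H]([C@@H](O)C/C=C/CC)C[C@H]1OC(C)=O | intermediate
16 | (2R,3R,5R)-5-[(1S,3E)-1-hydroxyhex-3-en-1-yl]-2-[(2E)-5-(trimethylsilyl)pent-2-en-4-yn-1-yl]oxolan-3-yl acetate | C[Si](C)(C)C#C/C=C/C[C@H]1O[C@@H]([C@@H](O)C/C=C/CC)C[C@H]1OC(C)=O | intermediate
17 | (2R,3R,5R)-5-[(1R,3E)-1-bromohex-3-en-1-yl]-2-[(2E)-5-(trimethylsilyl)pent-2-en-4-yn-1-yl]oxolan-3-yl acetate | C[Si](C)(C)C#C/C=C/C[C@H]1O[C@@H]([C@H](Br)C/C=C/CC)C[C@H]1OC(C)=O | intermediate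
18 | trans-kumausyne, (2R,3R,5R)-5-[(1R,3E)-1-bromohex-3-en-1-yl]-2-[(2E)-pent-2-en-4-yn-1-yl]oxolan-3-yl acetate | C#C/C=C/C[C@H]1O[C@@H]([C@H](Br)C/C=C/CC)C[C@H]1OC(C)=O | target

**Step count and risks**

Total step count: 16. Longest linear sequence: 16 steps (1 to 18); compound 5 enters at step 4.

Steps most likely to fail:

1. Step 5. The unsubstituted vinyl group is a weak π-nucleophile, so acetal cleavage, oligomerisation or capture of the oxocarbenium ion by the silyl ether oxygen may outrun the Prins step, and the kinetic cis acetyl group may epimerise before it is oxidised. The fallback sets out from 5 and returns to the route at 8. Mukaiyama aldol addition of 2-(trimethylsilyloxy)buta-1,3-diene to 5, catalysed by the enantiomer of [Cu(Ph-pybox)](SbF6)2 that delivers the (R)-aldol, should give after desilylating work-up (5R)-6-(benzyloxy)-5-hydroxyhex-1-en-3-one F1. Hydroxyl-directed anti reduction with Me4NBH(OAc)3 (Evans–Saksena reduction) should give (2R,4R)-1-(benzyloxy)hex-5-ene-2,4-diol F2. Oxycarbonylation with PdCl2 (cat.), CuCl2, NaOAc and CO in AcOH closes the oxolane at O1–C2: 5-exo oxypalladation by the C2 hydroxyl, CO insertion and lactonisation by the allylic hydroxyl should give the cis-fused, all-cis lactone (3aR,5R,6aR)-5-[(benzyloxy)methyl]tetrahydrofuro[3,2-b]furan-2(3H)-one F3. LiAlH4 reduction gives (2R,3R,5R)-5-[(benzyloxy)methyl]-2-(2-hydroxyethyl)oxolan-3-ol F4. Selective silylation of the primary hydroxyl with t-BuPh2SiCl and imidazole gives (2R,3R,5R)-5-[(benzyloxy)methyl]-2-{2-[(tert-butyldiphenylsilyl)oxy]ethyl}oxolan-3-ol F5. Acetylation with Ac2O, pyridine and DMAP gives 8.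

2. Step 15. At 70 °C the oxolane oxygen may take part in the ionisation of the alkoxyphosphonium ion (retention or ring expansion through an oxonium ion), and E2 loss toward the allylic CH2 may compete with SN2. The fallback sets out from 16 and returns at 17. The alcohol is converted with ClCH2SO2Cl and pyridine at 0 °C into the isolated sulfonate (2R,3R,5R)-5-[(1S,3E)-1-{[(chloromethyl)sulfonyl]oxy}hex-3-en-1-yl]-2-[(2E)-5-(trimethylsilyl)pent-2-en-4-yn-1-yl]oxolan-3-yl acetate F6. This very reactive leaving group is then displaced with Bu4NBr in THF at or near room temperature, a separate low-temperature SN2 step with inversion that gives 17.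

3. Step 10. Thermodynamic control in the cross-metathesis may leave a share of the Z alkene that cannot be separated, and ruthenium hydrides may move the double bond. The fallback sets out from 11 and returns at 13. Silylation with Et3SiOTf and 2,6-lutidine gives (2R,3R,5R)-2-{2-[(tert-butyldiphenylsilyl)oxy]ethyl}-5-[(1S)-1-[(triethylsilyl)oxy]but-3-en-1-yl]oxolan-3-yl acetate F7. Ozonolysis (O3, then PPh3) gives (2R,3R,5R)-2-{2-[(tert-butyldiphenylsilyl)oxy]ethyl}-5-[(1S)-3-oxo-1-[(triethylsilyl)oxy]propyl]oxolan-3-yl acetate F8. Julia–Kocienski olefination with 1-phenyl-5-(propylsulfonyl)-1H-tetrazole and KN(SiMe3)2 in DME at −60 °C sets the E alkene kinetically and gives (2R,3R,5R)-2-{2-[(tert-butyldiphenylsilyl)oxy]ethyl}-5-[(1S,3E)-1-[(triethylsilyl)oxy]hex-3-en-1-yl]oxolan-3-yl acetate F9. HF·pyridine then removes both silyl groups and gives 13.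

**Further compounds**

F1 | step 5 | (5R)-6-(benzyloxy)-5-hydroxyhex-1-en-3-one | C=CC(=O)C[C@@H](O)COCc1ccccc1
F2 | step 5 | (2R,4R)-1-(benzyloxy)hex-5-ene-2,4-diol | C=C[C@H](O)C[C@@H](O)COCc1ccccc1
F3 | step 5 | (3aR,5R,6aR)-5-[(benzyloxy)methyl]tetrahydrofuro[3,2-b]furan-2(3H)-one | O=C1C[C@H]2O[C@@H](COCc3ccccc3)C[C@H]2O1
F4 | step 5 | (2R,3R,5R)-5-[(benzyloxy)methyl]-2-(2-hydroxyethyl)oxolan-3-ol | OCC[C@H]1O[C@@H](COCc2ccccc2)C[C@H]1O
F5 | step 5 | (2R,3R,5R)-5-[(benzyloxy)methyl]-2-{2-[(tert-butyldiphenylsilyl)oxy]ethyl}oxolan-3-ol | CC(C)(C)[Si](c1ccccc1)(c1ccccc1)OCC[C@H]1O[C@@H](COCc2ccccc2)C[C@H]1O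
F6 | step 15 | (2R,3R,5R)-5-[(1S,3E)-1-{[(chloromethyl)sulfonyl]oxy}hex-3-en-1-yl]-2-[(2E)-5-(trimethylsilyl)pent-2-en-4-yn-1-yl]oxolan-3-yl acetate | C[Si](C)(C)C#C/C=C/C[C@H]1O[C@@H]([C@@H](OS(=O)(=O)CCl)C/C=C/CC)C[C@H]1OC(C)=O
F7 | step 10 | (2R,3R,5R)-2-{2-[(tert-butyldiphenylsilyl)oxy]ethyl}-5-[(1S)-1-[(triethylsilyl)oxy]but-3-en-1-yl]oxolan-3-yl acetate | CC(C)(C)[Si](c1ccccc1)(c1ccccc1)OCC[C@H]1O[C@@H]([C@@H](O[Si](CC)(CC)CC)CC=C)C[C@H]1OC(C)=O
F8 | step 10 | (2R,3R,5R)-2-{2-[(tert-butyldiphenylsilyl)oxy]ethyl}-5-[(1S)-3-oxo-1-[(triethylsilyl)oxy]propyl]oxolan-3-yl acetate | CC(C)(C)[Si](c1ccccc1)(c1ccccc1)OCC[C@H]1O[C@@H]([C@@H](O[Si](CC)(CC)CC)CC=O)C[C@H]1OC(C)=O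
F9 | step 10 | (2R,3R,5R)-2-{2-[(tert-butyldiphenylsilyl)oxy]ethyl}-5-[(1S,3E)-1-[(triethylsilyl)oxy]hex-3-en-1-yl]oxolan-3-yl acetate | CC(C)(C)[Si](c1ccccc1)(c1ccccc1)OCC[C@H]1O[C@@H]([C@@H](O[Si](CC)(CC)CC)C/C=C/CC)C[C@H]1OC(C)=O
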